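Take the partner to be the gas in solution, which is our own reading: it starts at nothing and has the saturation concentration 200 mM as its ceiling.

| flask | starting material | gas | remark | time |
|---|---|---|---|---|
| north-east | 0.67 M (in portions, 3) | 200 mM (held) | run made earlier; portions every 2.0 h |  |
| north | 1.5 M (in portions, 3) | 200 mM (held) | run made earlier; portions every 2.0 h |  |
| flask | 1.0 M (in portions, 3) | 200 mM (held) | the portions of starting material follow each other after 2.0 h, the first at the start | 6.0 h |

- north-east (time / h: target / %, side product / %, starting material / %): 1.33: 12.0, 0.9, 22.3; 2.50: 24.4, 5.4, 38.6; 4.00: 41.7, 9.5, 16.3; 5.00: 56.9, 15.9, 26.4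
- north (time / h: target / %, side product / %, starting material / %): 0.417: 2.9, 0, 31.5; 0.833: 7.2, 0.1, 25.9; 2.00: 14.5, 4.6, 14.6; 5.00: 46.7, 26.0, 28.1

(standard deviation of a reading: 1 percentage point)

- the earlier runs were read with a standard deviation of 1 percentage point
- at the start none of the gas is in solution

- the target in the flask at 6.0 h, as a percentage of the starting material charged
- the side product in the flask at 6.0 h, as a percentage of the starting material charged
- the starting material in the flask at 6.0 h, as a percentage of the starting material charged
- concentration of partner at 6.0 h, in M

Two rates act on c(partner): uptake, proportional to the gap below saturation, and draw, proportional to c(starting material) times c(partner). Equating them (a steady-state estimate) gives c(partner) = saturation/(1 + c(starting material)/K), with K the balance concentration, the c(starting material) at which partner sits at half of saturation.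

The readings give K. Target gained per hour, over starting material present, is 0.420 h⁻¹ at 0.184 M in the north-east run, and 0.360 h⁻¹ at 0.431 M early in the north run. This figure should follow c(partner), so the pair gives K = 1.30 M, a loose reading given the scatter of 1 percentage point.

The forecast gives target 56 %, side product 26 %, starting material 17 % and partner 0.3 M, taking the partner as “a co-product of the target”. We differ: its starting material in our balance gives partner 0.177 M, lower than its figure.

The flask gives target 58.9 %, side product 27.4 %, starting material 13.7 % and partner 0.173 M, so the forecast's partner is too high by a factor of 1.73.

    starting material + partner → target + by-product (k = 2.37 L mol⁻¹ h⁻¹)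
    gas ⇌ partner, rate k2*(csat - [partner]) (kL = 2.65 h⁻¹)
    starting material + by-product → side product (k = 0.904 L mol⁻¹ h⁻¹)

With K, the flask's own starting material gives partner 0.181 M against 0.173 M, and the neighbour flask charged with 0.60 M gives 0.188 M against 0.182 M. In the flask, partner was 0.136 M at 0.600 h and 0.155 M at 3.00 h, by which time uptake of gas had behind it 59 % of its turnover up to 6.00 h, and at 6.00 h target stood at 58.9 % with starting material at 13.7 %.

The numbers in the tables come from a simulation with constants of no real substance; noise was put on by code.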